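The plan rests on cutting the C7–C16 bond of the eleven-membered ring C. Six consecutive ring C atoms form an oxy-Cope product pattern: acetoxy carbon C9, methylene-bearing C8, ring B methine C7, ring-fusion methine C16, methyl-bearing C15 and bridgehead C1. The C15=C1 alkene is shared with cyclohexene ring A. One anionic [3,3] shift enlarges a cycloheptanol to ring C, makes C7–C16 with both stereocentres and installs the bridgehead alkene. It also leaves a C9/C8 enolate that formaldehyde traps as the masked methylene. The precursor is a spiro[5.6] alcohol, a 1-(E-alkenyl)cycloheptanol whose adjacent spiro carbon C1 lies in a silyloxycyclohexadiene made by semipinacol ring expansion. Gold catalysis closes ring B last.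

Key step: step 18

Atom labels, used for every compound: ring A = C1, C2, C3, C4, C16, C15; ring B = C4, C5, C6, C7, C16; ring C = C1, C15, C16, C7, C8, C9, C10, C11, C12, C13, C14. C17, C18 and C20 are the methyl groups on C15, C4 and C12, and C19 is the exocyclic methylene carbon. TIPS = triisopropylsilyl, PMB = 4-methoxybenzyl.

Remark on the chemistry: three centres are drawn as one epimer although either epimer serves. These are C4 between steps 9 and 15 (then erased), the C9 carbinol centre made in step 17 (both epimers fit the same chair and differ only in enolate geometry), and C8 between steps 18 and 23 (then erased).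

Step 1
Reactants: 1 4-methylcyclohexanone
Product: 2 (S)-trimethyl[(4-methylcyclohex-1-en-1-yl)oxy]silane
Conditions: (R,R)-bis(1-phenylethyl)amine·HCl, n-BuLi (2 equiv), THF, −78 to 0 °C; TMSCl, then 1, −100 °C
Reagents that add atoms: chlorotrimethylsilane, C[Si](C)(C)Cl
Why: Enantioselective deprotonation of a prochiral ketone with a C2-symmetric chiral lithium amide under in situ silyl quench, in which the base takes one of the two enantiotopic axial α-protons and thereby turns C12 into an S stereocentre, LiCl from the amine salt sharpening the selection.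

Step 2
Reactants: 2 (S)-trimethyl[(4-methylcyclohex-1-en-1-yl)oxy]silane
Product: 4 (4S)-2-hydroxy-4-methylcyclohexanone as a C14 epimer mixture, via silyloxy ketone 3 (not isolated)
Conditions: mCPBA, NaHCO3, CH2Cl2, −20 °C; then 1 M HCl, THF, 0 °C
Reagents that add atoms: 3-chloroperoxybenzoic acid, OOC(=O)c1cccc(Cl)c1
Why: Rubottom oxidation, in which the peracid epoxidises the electron-rich enol ether, silyl migration gives 3 and dilute acid frees the ketol; C14 arises as an epimer mixture that step 4 corrects and C12 is not touched.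

Step 3
Reactants: 4 (4S)-2-hydroxy-4-methylcyclohexanone (C14 epimer mixture)
Product: 5 (4S)-4-methyl-2-(triisopropylsilyloxy)cyclohexanone (C14 epimer mixture)
Conditions: TIPSOTf, 2,6-lutidine, CH2Cl2, −78 to 0 °C
Reagents that add atoms: triisopropylsilyl triflate, CC(C)[Si](C(C)C)(C(C)C)OS(=O)(=O)C(F)(F)F
Why: Silyl ether formation with a silyl triflate and a hindered pyridine base, quick enough at low temperature to forestall dimerisation or carbonyl transposition of the ketol, with no change at any stereocentre.

Step 4
Reactants: 5 (4S)-4-methyl-2-(triisopropylsilyloxy)cyclohexanone (C14 epimer mixture)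
Product: 6 (2S,4S)-4-methyl-2-(triisopropylsilyloxy)cyclohexanone (cis)
Conditions: DBU (20 mol %), toluene, rt to 40 °C; chromatography, trans isomer recycled
Reagents that add atoms: none
Why: Base-catalysed epimerisation through the enolate (thermodynamic control), which should favour the cis isomer with methyl and silyloxy groups both equatorial and so sets C14 relative to C12, the separated trans isomer being resubmitted.

Step 5
Reactants: 7 4-bromo-m-xylene (1-bromo-2,4-dimethylbenzene)
Product: 8 1-bromo-5-iodo-2,4-dimethylbenzene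
Conditions: NIS, CF3CO2H, rt
Reagents that add atoms: N-iodosuccinimide, O=C1CCC(=O)N1I
Why: Electrophilic aromatic iodination, directed to the one unhindered position that is ortho to one methyl group and para to the other.

Step 6
Reactants: 8 1-bromo-5-iodo-2,4-dimethylbenzene
Product: 9 1-bromo-5-methoxy-2,4-dimethylbenzene
Conditions: CuI (10 mol %), 1,10-phenanthroline (20 mol %), Cs2CO3, MeOH, 110 °C, sealed tube
Reagents that add atoms: methanol, CO
Why: Ullmann-type copper-catalysed C–O coupling, which engages the aryl iodide much faster than the aryl bromide and so keeps bromine for the lithiation.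

Step 7
Reactants: 9 1-bromo-5-methoxy-2,4-dimethylbenzene; 6 (2S,4S)-4-methyl-2-(triisopropylsilyloxy)cyclohexanone
Product: 11 (1S,2S,4S)-1-(5-methoxy-2,4-dimethylphenyl)-4-methyl-2-(triisopropylsilyloxy)cyclohexan-1-ol, via aryllithium 10 (not isolated)
Conditions: n-BuLi, THF, −78 °C; then 6, −78 °C; NH4Cl
Reagents that add atoms: none
Why: Bromine–lithium exchange and 1,2-addition of the aryllithium to the ketone, the bulky nucleophile taking the equatorial trajectory on the chair of 6 so that the aryl group ends equatorial and trans to the silyloxy group at the new C9 carbinol centre, which serves only as a relay.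

Step 8
Reactants: 11 tertiary benzylic alcohol
Product: 13 methoxycyclohexa-1,4-diene carbinol, via lithium alkoxide 12 (not isolated)
Conditions: n-BuLi (1.0 equiv), THF, −78 °C; then Li, NH3/THF, t-BuOH, −78 to −33 °C; isoprene, then NH4Cl
Reagents that add atoms: none
Why: Birch reduction, which protonates the two unsubstituted, para-related carbons C2 and C16 and leaves all four substituents on the C3=C4 and C15=C1 alkenes, while the preformed alkoxide and destruction of excess lithium before protonation protect the benzylic C–O bond from reductive cleavage.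

Step 9
Reactants: 13 methoxycyclohexa-1,4-diene carbinol
Product: 14 3-[(1S,2S,4S)-1-hydroxy-4-methyl-2-(triisopropylsilyloxy)cyclohexyl]-4,6-dimethylcyclohex-3-en-1-one (β,γ-enone)
Conditions: oxalic acid (20 mol %), THF/H2O, 0 °C to rt
Reagents that add atoms: water, O
Why: Kinetic hydrolysis of the enol ether with a weak acid, which protonates C4, keeps the C15=C1 alkene out of conjugation and is too mild to ionise the tertiary allylic alcohol.

Step 10
Reactants: 14 β,γ-enone
Product: 16 C2 hydroxy β,γ-enone, via dipotassium dienolate 15 (not isolated)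
Conditions: KHMDS (2.1 equiv), THF, −78 °C; then 2-(phenylsulfonyl)-3-phenyloxaziridine, −78 °C; AcOH
Reagents that add atoms: 2-(phenylsulfonyl)-3-phenyloxaziridine, O=S(=O)(c1ccccc1)N1OC1c1ccccc1
Why: Enolate hydroxylation with an N-sulfonyloxaziridine: after the alkoxide forms, the base removes a C2 proton (α to the ketone and allylic), the extended enolate reacts at its α carbon, and the oxidant should approach the face left open by the C14 silyloxy group, which lies over C2 in the rotamer that turns C14 away from the C15 methyl group.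

Step 11
Reactants: 16 C2 hydroxy β,γ-enone
Product: 17 epoxy diol (C1–C15 epoxide cis to the C2 hydroxyl)
Conditions: VO(acac)2 (5 mol %), t-BuOOH (decane), CH2Cl2, 0 °C
Reagents that add atoms: tert-butyl hydroperoxide, CC(C)(C)OO
Why: Hydroxyl-directed epoxidation of an allylic alcohol, in which vanadium bound to the ring hydroxyl at C2 delivers oxygen to the same face of the tetrasubstituted alkene and thus sets C1 and C15 cis to the C2 oxygen.

Step 12
Reactants: 17 epoxy diol
Product: 18 α-hydroxy epoxide with C2 PMB ether
Conditions: 2-(4-methoxybenzyloxy)-4-methylquinoline, MeOTf, MgO, PhCF3, 0 °C to rt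
Reagents that add atoms: 2-(4-methoxybenzyloxy)-4-methylquinoline, COc1ccc(COc2cc(C)c3ccccc3n2)cc1
Why: Ether formation by transfer of the PMB group from an N-methylquinolinium salt under neutral, MgO-buffered conditions, chosen because alkoxide bases would open the β,γ-epoxy ketone by elimination and acid catalysts would open the epoxide too early, the tertiary carbinol being too hindered to react.

Step 13
Reactants: 18 α-hydroxy epoxide with C2 PMB ether
Product: 19 spiro[5.6] diketone with C15 tertiary alcohol (C9 cis to the C2 ether and to the C15 hydroxyl, C14 trans to them)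
Conditions: ZnBr2 (20 mol %), CH2Cl2, −20 °C to rt
Reagents that add atoms: none
Why: Semipinacol rearrangement of a tertiary α-hydroxy epoxide: ZnBr2 bridges the carbinol and epoxide oxygens, the C1–O bond is the one whose cleavage can be concerted with carbonyl formation at C9, and C14, the more substituted neighbour whose oxygen lone pair supports the electron-deficient transition state, shifts to C1 anti to the leaving oxygen with retention at C14 and inversion at C1, which fixes the spiro centre.

Step 14
Reactants: 19 spiro[5.6] diketone with C15 tertiary alcohol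
Product: 20 spiro diketone with C15=C16 alkene
Conditions: methyl N-(triethylammoniosulfonyl)carbamate inner salt, toluene, 60 °C
Reagents that add atoms: none
Why: Dehydration of the tertiary alcohol by thermal syn elimination of its sulfamate ester under neutral conditions that avoid retro-aldol cleavage, C1 offering no hydrogen and the more substituted ring alkene C15=C16 being preferred over the exocyclic one.

Step 15
Reactants: 20 spiro diketone with C15=C16 alkene
Product: 21 spiro cycloheptanone with silyl dienol ether ring (C3 OTIPS, C3=C4, C15=C16)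
Conditions: TIPSOTf (1.1 equiv), Et3N, CH2Cl2, −78 to 0 °C
Reagents that add atoms: triisopropylsilyl triflate, CC(C)[Si](C(C)C)(C(C)C)OS(=O)(=O)C(F)(F)F
Why: Soft enolisation to a silyl dienol ether, in which carbonyl silylation is reversible and the deciding deprotonation is fastest at C4–H (α to C3=O and allylic), so that the conjugated diene forms, the stereocentre at C4 vanishes and the more hindered C9 ketone stays free.

Step 16
Reactants: 22 3-(trimethylsilyl)propynal
Product: 23 (E)-1-iodo-4-(trimethylsilyl)but-1-en-3-yne
Conditions: CrCl2 (6 equiv), CHI3 (2 equiv), THF, 0 °C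
Reagents that add atoms: iodoform, IC(I)I
Why: Takai olefination, whose gem-dichromium reagent converts the aldehyde into the E-iodoalkene, any Z isomer being removed by chromatography because the alkene geometry later sets C7.

Step 17
Reactants: 23 (E)-1-iodo-4-(trimethylsilyl)but-1-en-3-yne; 21 spiro cycloheptanone with silyl dienol ether ring
Product: 25 spiro 1-alkenylcycloheptanol, via alkenyllithium 24 (not isolated)
Conditions: t-BuLi (2 equiv), Et2O, −78 °C; then 21, LaCl3·2LiCl, THF, −78 °C; NH4Cl
Reagents that add atoms: none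
Why: Iodine–lithium exchange with retention of alkene geometry followed by lanthanide-assisted 1,2-addition, LaCl3·2LiCl raising carbonyl reactivity and suppressing enolisation of the hindered α-quaternary ketone while the silyl dienol ether masks C3, the configuration of the new C9 carbinol centre being of no consequence.

Step 18
Reactants: 25 spiro 1-alkenylcycloheptanol
Product: 28 bridged eleven-membered hydroxymethyl ketone, via potassium alkoxide 26 (not isolated), via potassium enolate 27 (not isolated)
Conditions: KHMDS (1.0 equiv), 18-crown-6, THF, −78 to 0 °C; then CH2O (monomer in THF), −78 °C; NH4Cl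
Reagents that add atoms: formaldehyde, C=O
Why: KHMDS turns 25 into the potassium alkoxide 26, whose oxido group weakens the crowded C9–C1 bond, and a concerted anionic oxy-Cope [3,3] shift follows in which alkenyl carbon C7 bonds to diene carbon C16 while C9–C1 breaks and the ring A alkene moves to C15=C1, giving enolate 27, which adds to formaldehyde (aldol addition). The closest known reaction type is the four-atom ring expansion of 1-alkenyl-2-vinylcycloalkanols by anionic oxy-Cope rearrangement, including variants that deliver bridgehead alkenes. Ring C is closed by ring expansion of the seven-membered ring through a six-membered chair transition state rather than by end-to-end cyclisation, the C15=C1 alkene being cis in ring A and therefore E in ring C. C16 is controlled by the spiro centre C1, since the new bond must form on the ring A face from which C9 departs, C7 by the E alkene geometry within the chair, and C8 by the face of formaldehyde attack, which is irrelevant because step 23 erases it. The step needs chair over boat, secured because the boat would push C8 against the C3 silyloxy group, and rearrangement over heterolysis of C9–C1 with loss of the C2 ether and aromatisation, served by one equivalent of base, low temperature and a neutral quench. No regiochemical alternative exists because C15=C16 is the only alkene allylic to C1.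

Step 19
Reactants: 28 bridged eleven-membered hydroxymethyl ketone
Product: 29 primary acetate of 28
Conditions: Ac2O, pyridine, CH2Cl2, 0 °C
Reagents that add atoms: acetic anhydride, CC(=O)OC(C)=O
Why: Acetylation of the primary alcohol with pyridine as the only base, mild enough to leave the β-acetoxy ketone uneliminated and the sensitive ring A diene intact.

Step 20
Reactants: 29 primary acetate of 28
Product: 30 terminal alkyne acetate
Conditions: AgNO3 (10 mol %), CH2Cl2/MeOH/H2O, rt
Reagents that add atoms: none
Why: Silver-catalysed protiodesilylation of the alkynylsilane under neutral conditions, preferred to carbonate in methanol or fluoride, which would cleave or eliminate the acetate or attack the silyl enol ether.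

Step 21
Reactants: 30 terminal alkyne acetate
Product: 31 tricyclic cyclopentene diketone (rings A, B and C complete, C5=C6, C3=O)
Conditions: [(2-biphenylyl)(t-Bu)2P]Au(NCMe)SbF6 (5 mol %), 2,6-di-tert-butyl-4-methylpyridine (10 mol %), MeOH (5 equiv), CH2Cl2, 0 °C to rt
Reagents that add atoms: none
Why: Gold-catalysed 5-endo-dig carbocyclisation of a silyl enol ether onto a terminal alkyne (Conia-ene type), in which C4 attacks the gold-activated C5, methanol takes the silyl group and protonates the vinylgold species, the short C16–C7 tether allows bonding only on the ring A face that carries C7 and so forces the cis-fused quaternary C4, and the hindered pyridine traps adventitious acid that could ionise the C2 ether.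

Step 22
Reactants: 31 tricyclic cyclopentene diketone
Product: 32 tricyclic cyclopentane diketone acetate
Conditions: KO2CN=NCO2K, AcOH, MeOH/CH2Cl2, 0 °C to rt
Reagents that add atoms: none
Why: Diimide reduction, which saturates the strained cis-disubstituted C5=C6 alkene and leaves the tetrasubstituted C15=C1 alkene, both ketones, the PMB ether and the still masked methylene alone.

Step 23
Reactants: 32 tricyclic cyclopentane diketone acetate
Product: 33 α-methylene ketone (C8=C19, C9=O)
Conditions: DBU (1.1 equiv), CH2Cl2, 0 °C
Reagents that add atoms: none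
Why: E1cB elimination of acetic acid from the β-acetoxy ketone, which unveils the C8=C19 methylene, erases the C8 centre and is kept short and cold to spare the base-sensitive C2–H next to the C3 ketone.

Step 24
Reactants: 33 α-methylene ketone
Product: 34 (9R) allylic alcohol
Conditions: (S)-2-methyl-CBS-oxazaborolidine (20 mol %), catecholborane, toluene, −78 °C
Reagents that add atoms: none
Why: Corey–Bakshi–Shibata reduction, in which the S catalyst treats the α-methylene side as the large group and should deliver hydride to give the 9R allylic alcohol under reagent control, the C3 ketone being shielded by quaternary C4 and the C2 ether.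

Step 25
Reactants: 34 (9R) allylic alcohol
Product: 35 C9,C14 diol
Conditions: HF·pyridine, pyridine, THF, 0 °C to rt
Reagents that add atoms: none
Why: Fluoride-mediated cleavage of the secondary silyl ether under buffered, weakly acidic conditions that avoid enolisation at C2.

Step 26
Reactants: 35 C9,C14 diol
Product: 36 C9,C14 diacetate with C2 PMB ether
Conditions: Ac2O, DMAP (cat), pyridine, CH2Cl2, 0 °C to rt
Reagents that add atoms: acetic anhydride, CC(=O)OC(C)=O
Why: Esterification of both secondary allylic alcohols with acetic anhydride under nucleophilic catalysis, with retention at C9 and C14.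

Step 27
Reactants: 36 C9,C14 diacetate with C2 PMB ether
Product: 37 diacetate α-hydroxy ketone (C2 OH, C3=O)
Conditions: DDQ, CH2Cl2/pH 7 buffer, 0 °C
Reagents that add atoms: none
Why: Oxidative cleavage of the PMB ether by DDQ through hydride abstraction and hydrolysis of the oxocarbenium ion, to which acetates, ketone and unactivated alkenes are inert.

Step 28
Reactants: 37 diacetate α-hydroxy ketone
Product: 38 target CNP0286573.1
Conditions: Me4NBH(OAc)3, MeCN/AcOH, −30 °C
Reagents that add atoms: none
Why: Hydroxyl-directed reduction (Saksena–Evans type), in which the C2 hydroxyl exchanges onto boron and hydride is delivered to the C3 ketone from the same face, so that the new C3 hydroxyl stands trans to the C2 hydroxyl, while acetates and alkenes do not react with this mild hydride.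

Compound list
1 | 4-methylcyclohexanone | CC1CCC(=O)CC1 | starting material
2 | (S)-trimethyl[(4-methylcyclohex-1-en-1-yl)oxy]silane | C[Si](C)(C)OC1=CC[C@@H](C)CC1 | intermediate
3 | (4S)-4-methyl-2-(trimethylsilyloxy)cyclohexanone, C14 epimers, not isolated | O=C1CC[C@H](C)CC1O[Si](C)(C)C | intermediate
4 | (4S)-2-hydroxy-4-methylcyclohexanone, C14 epimers | O=C1CC[C@H](C)CC1O | intermediate
5 | (4S)-4-methyl-2-(triisopropylsilyloxy)cyclohexanone, C14 epimers | O=C1CC[C@H](C)CC1O[Si](C(C)C)(C(C)C)C(C)C | intermediate
6 | (2S,4S)-4-methyl-2-(triisopropylsilyloxy)cyclohexanone, cis | O=C1CC[C@H](C)C[C@@H]1O[Si](C(C)C)(C(C)C)C(C)C | intermediate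
7 | 4-bromo-m-xylene | Cc1ccc(Br)c(C)c1 | starting material
8 | 1-bromo-5-iodo-2,4-dimethylbenzene | Cc1cc(C)c(I)cc1Br | intermediate
9 | 1-bromo-5-methoxy-2,4-dimethylbenzene | COc1cc(Br)c(C)cc1C | intermediate
10 | (5-methoxy-2,4-dimethylphenyl)lithium, not isolated | [Li]c1cc(OC)c(C)cc1C | intermediate
11 | (1S,2S,4S)-1-(5-methoxy-2,4-dimethylphenyl)-4-methyl-2-(triisopropylsilyloxy)cyclohexan-1-ol, aryl trans to OTIPS | O[C@]1(c2cc(OC)c(C)cc2C)CC[C@H](C)C[C@@H]1O[Si](C(C)C)(C(C)C)C(C)C | intermediate
12 | lithium alkoxide of 11, not isolated | [Li+].[O-][C@]1(c2cc(OC)c(C)cc2C)CC[C@H](C)C[C@@H]1O[Si](C(C)C)(C(C)C)C(C)C | intermediate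
13 | (1S,2S,4S)-1-(5-methoxy-2,4-dimethylcyclohexa-1,4-dien-1-yl)-4-methyl-2-(triisopropylsilyloxy)cyclohexan-1-ol | O[C@]1(C2=C(C)CC(C)=C(OC)C2)CC[C@H](C)C[C@@H]1O[Si](C(C)C)(C(C)C)C(C)C | intermediate
14 | β,γ-enone, 3-[(1S,2S,4S)-1-hydroxy-4-methyl-2-(triisopropylsilyloxy)cyclohexyl]-4,6-dimethylcyclohex-3-en-1-one | O[C@]1(C2=C(C)C[C@@H](C)C(=O)C2)CC[C@H](C)C[C@@H]1O[Si](C(C)C)(C(C)C)C(C)C | intermediate
15 | dipotassium alkoxide dienolate of 14, not isolated | [K+].[K+].[O-][C@]1(C2=C(C)C[C@@H](C)C([O-])=C2)CC[C@H](C)C[C@@H]1O[Si](C(C)C)(C(C)C)C(C)C | intermediate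
16 | C2 hydroxy β,γ-enone, C2 configured as in the target | O[C@]1(C2=C(C)C[C@@H](C)C(=O)[C@@H]2O)CC[C@H](C)C[C@@H]1O[Si](C(C)C)(C(C)C)C(C)C | intermediate
17 | epoxy diol, C1–C15 epoxide cis to the C2 hydroxyl | O[C@]1([C@@]23O[C@]2(C)C[C@@H](C)C(=O)[C@@H]3O)CC[C@H](C)C[C@@H]1O[Si](C(C)C)(C(C)C)C(C)C | intermediate
18 | α-hydroxy epoxide with C2 PMB ether | O[C@]1([C@@]23O[C@]2(C)C[C@@H](C)C(=O)[C@@H]3OCc2ccc(OC)cc2)CC[C@H](C)C[C@@H]1O[Si](C(C)C)(C(C)C)C(C)C | intermediate
19 | spiro[5.6] diketone with C15 tertiary alcohol, C9 cis to the C2 ether | O=C1CC[C@H](C)C[C@H](O[Si](C(C)C)(C(C)C)C(C)C)[C@]12[C@](C)(O)C[C@@H](C)C(=O)[C@@H]2OCc1ccc(OC)cc1 | intermediate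
20 | spiro diketone with C15=C16 alkene | O=C1CC[C@H](C)C[C@H](O[Si](C(C)C)(C(C)C)C(C)C)[C@]12C(C)=C[C@@H](C)C(=O)[C@@H]2OCc1ccc(OC)cc1 | intermediate
21 | spiro cycloheptanone with silyl dienol ether ring | O=C1CC[C@H](C)C[C@H](O[Si](C(C)C)(C(C)C)C(C)C)[C@]12C(C)=CC(C)=C(O[Si](C(C)C)(C(C)C)C(C)C)[C@@H]2OCc1ccc(OC)cc1 | intermediate
22 | 3-(trimethylsilyl)propynal | C[Si](C)(C)C#CC=O | starting material
23 | (E)-1-iodo-4-(trimethylsilyl)but-1-en-3-yne | C[Si](C)(C)C#C/C=C/I | intermediate
24 | (E)-[4-(trimethylsilyl)but-1-en-3-yn-1-yl]lithium, not isolated | [Li]/C=C/C#C[Si](C)(C)C | intermediate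
25 | spiro 1-alkenylcycloheptanol, oxy-Cope precursor | O[C@@]1(/C=C/C#C[Si](C)(C)C)CC[C@H](C)C[C@H](O[Si](C(C)C)(C(C)C)C(C)C)[C@]12C(C)=CC(C)=C(O[Si](C(C)C)(C(C)C)C(C)C)[C@@H]2OCc1ccc(OC)cc1 | intermediate
26 | potassium alkoxide of 25, not isolated | [K+].[O-][C@@]1(/C=C/C#C[Si](C)(C)C)CC[C@H](C)C[C@H](O[Si](C(C)C)(C(C)C)C(C)C)[C@]12C(C)=CC(C)=C(O[Si](C(C)C)(C(C)C)C(C)C)[C@@H]2OCc1ccc(OC)cc1 | intermediate
27 | ring-expanded potassium C9/C8 enolate, not isolated | [K+].[O-]/C1=C/[C@H](C#C[Si](C)(C)C)[C@@H]2C(C)=C(O[Si](C(C)C)(C(C)C)C(C)C)[C@H](OCc3ccc(OC)cc3)C(=C2C)[C@@H](O[Si](C(C)C)(C(C)C)C(C)C)C[C@@H](C)CC1 | intermediate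
28 | bridged eleven-membered ketone with C8 hydroxymethyl group | O=C1CC[C@H](C)C[C@H](O[Si](C(C)C)(C(C)C)C(C)C)C2=C(C)[C@H]([C@@H](C#C[Si](C)(C)C)[C@H]1CO)C(C)=C(O[Si](C(C)C)(C(C)C)C(C)C)[C@@H]2OCc1ccc(OC)cc1 | intermediate
29 | primary acetate of 28 | O=C1CC[C@H](C)C[C@H](O[Si](C(C)C)(C(C)C)C(C)C)C2=C(C)[C@H]([C@@H](C#C[Si](C)(C)C)[C@H]1COC(C)=O)C(C)=C(O[Si](C(C)C)(C(C)C)C(C)C)[C@@H]2OCc1ccc(OC)cc1 | intermediate
30 | terminal alkyne acetate | O=C1CC[C@H](C)C[C@H](O[Si](C(C)C)(C(C)C)C(C)C)C2=C(C)[C@H]([C@@H](C#C)[C@H]1COC(C)=O)C(C)=C(O[Si](C(C)C)(C(C)C)C(C)C)[C@@H]2OCc1ccc(OC)cc1 | intermediate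
31 | tricyclic cyclopentene diketone, cis-fused rings A and B | CC(=O)OC[C@H]1C(=O)CC[C@H](C)C[C@H](O[Si](C(C)C)(C(C)C)C(C)C)C2=C(C)[C@@H]3[C@H]1C=C[C@]3(C)C(=O)[C@@H]2OCc1ccc(OC)cc1 | intermediate
32 | tricyclic cyclopentane diketone acetate | CC(=O)OC[C@H]1C(=O)CC[C@H](C)C[C@H](O[Si](C(C)C)(C(C)C)C(C)C)C2=C(C)[C@@H]3[C@H]1CC[C@]3(C)C(=O)[C@@H]2OCc1ccc(OC)cc1 | intermediate
33 | α-methylene ketone | C=C1C(=O)CC[C@H](C)C[C@H](O[Si](C(C)C)(C(C)C)C(C)C)C2=C(C)[C@@H]3[C@H]1CC[C@]3(C)C(=O)[C@@H]2OCc1ccc(OC)cc1 | intermediate
34 | (9R) allylic alcohol | C=C1[C@H](O)CC[C@H](C)C[C@H](O[Si](C(C)C)(C(C)C)C(C)C)C2=C(C)[C@@H]3[C@H]1CC[C@]3(C)C(=O)[C@@H]2OCc1ccc(OC)cc1 | intermediate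
35 | C9,C14 diol | C=C1[C@H](O)CC[C@H](C)C[C@H](O)C2=C(C)[C@@H]3[C@H]1CC[C@]3(C)C(=O)[C@@H]2OCc1ccc(OC)cc1 | intermediate
36 | C9,C14 diacetate with C2 PMB ether | C=C1[C@H](OC(C)=O)CC[C@H](C)C[C@H](OC(C)=O)C2=C(C)[C@@H]3[C@H]1CC[C@]3(C)C(=O)[C@@H]2OCc1ccc(OC)cc1 | intermediate
37 | diacetate α-hydroxy ketone | C=C1[C@H](OC(C)=O)CC[C@H](C)C[C@H](OC(C)=O)C2=C(C)[C@@H]3[C@H]1CC[C@]3(C)C(=O)[C@@H]2O | intermediate
38 | CNP0286573.1, C9,C14 diacetate with trans C2,C3 diol (C2 OH cis to ring B) | C=C1[C@H](OC(C)=O)CC[C@H](C)C[C@H](OC(C)=O)C2=C(C)[C@@H]3[C@H]1CC[C@]3(C)[C@@H](O)[C@@H]2O | target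

Total step count: 28. Longest linear sequence: 25 steps (steps 1–4, 7–15 and 17–28, from 1 to 38).

Steps most likely to fail

1. Step 13 (semipinacol shift). Three processes compete with the wanted shift. The unsubstituted and less crowded C10 methylene may migrate in place of the oxygen-bearing C14. The epoxide may open at C15, the electronically less burdened carbon. The β,γ-epoxy ketone may open by elimination.

The fallback makes the C1–C14 bond by an aldol addition, where no choice of migrating group exists. It sets out from 18 and comes back at 19.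
- Et3N·3HF in MeCN would free the C14 hydroxyl and give the epoxy diol F1.
- Pb(OAc)4 in CH2Cl2 would cut the C9–C14 glycol bond to the epoxy keto aldehyde F2.
- SmI2 (divalent samarium, THF, −78 °C) would open the α,β-epoxy ketone reductively to a samarium enolate at C1. This enolate adds to the tethered aldehyde on the ring A face opposite to the C2 ether and the C15 alkoxide (reductive aldol), giving the spiro diol F3.
- In this variant C14 is re-created under chelate control.
- Selective silylation of the secondary hydroxyl with TIPSOTf and 2,6-lutidine returns 19.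

2. Step 18 (anionic oxy-Cope and formaldehyde capture). The alkoxide may cleave the C9–C1 bond heterolytically, after which loss of the C2 ether and aromatisation of ring A would be irreversible. Slow rearrangement would also expose the product diene to base.

The fallback removes all charge from the rearrangement. It sets out from 25 and comes back at 28.
- TMSOTf and 2,6-lutidine would give the trimethylsilyl ether F4.
- Heating in toluene in base-washed glass would bring about the neutral siloxy-Cope shift through the same chair, giving the ring-expanded trimethylsilyl enol ether F5.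
- One equivalent of MeLi in THF at 0 °C would cleave only this enol ether, since the TIPS enol ether is inert and the alkynylsilane reacts more slowly. This gives the lithium enolate F6.
- Monomeric formaldehyde at −78 °C converts F6 into 28.

3. Step 21 (gold-catalysed closure of ring B). The Lewis-acidic catalyst or trace acid may ionise the doubly allylic C2 ether and aromatise ring A. Alternatively, the enol ether may be protodesilylated before the C4–C5 bond forms.

The fallback closes ring B by enolate alkylation without any π-acid. It sets out from 30 and comes back at 32, which also makes step 22 unnecessary.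
- Dicyclohexylborane followed by Me3NO would convert the terminal alkyne into the aldehyde F7.
- LiAlH(Ot-Bu)3 at −78 °C would reduce only the aldehyde to the primary alcohol F8.
- I2, PPh3 and imidazole (Appel reaction) would give the primary iodide F9.
- One equivalent of Bu4NF in THF at −78 °C would release the C3/C4 enolate from the silyl enol ether. This enolate closes the five-membered ring by 5-exo-tet alkylation on the face that carries C7 and gives 32.

Further compounds
F1 | step 13 | epoxy diol | O[C@]1([C@@]23O[C@]2(C)C[C@@H](C)C(=O)[C@@H]3OCc2ccc(OC)cc2)CC[C@H](C)C[C@@H]1O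
F2 | step 13 | epoxy keto aldehyde | O=CC[C@@H](C)CCC(=O)[C@@]12O[C@]1(C)C[C@@H](C)C(=O)[C@@H]2OCc1ccc(OC)cc1
F3 | step 13 | spiro diol | O=C1CC[C@H](C)C[C@H](O)[C@]12[C@](C)(O)C[C@@H](C)C(=O)[C@@H]2OCc1ccc(OC)cc1
F4 | step 18 | trimethylsilyl ether | C[Si](C)(C)O[C@@]1(/C=C/C#C[Si](C)(C)C)CC[C@H](C)C[C@H](O[Si](C(C)C)(C(C)C)C(C)C)[C@]12C(C)=CC(C)=C(O[Si](C(C)C)(C(C)C)C(C)C)[C@@H]2OCc1ccc(OC)cc1
F5 | step 18 | ring-expanded trimethylsilyl enol ether | C[Si](C)(C)O/C1=C/[C@H](C#C[Si](C)(C)C)[C@@H]2C(C)=C(O[Si](C(C)C)(C(C)C)C(C)C)[C@H](OCc3ccc(OC)cc3)C(=C2C)[C@@H](O[Si](C(C)C)(C(C)C)C(C)C)C[C@@H](C)CC1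
F6 | step 18 | lithium enolate | [Li+].[O-]/C1=C/[C@H](C#C[Si](C)(C)C)[C@@H]2C(C)=C(O[Si](C(C)C)(C(C)C)C(C)C)[C@H](OCc3ccc(OC)cc3)C(=C2C)[C@@H](O[Si](C(C)C)(C(C)C)C(C)C)C[C@@H](C)CC1
F7 | step 21 | aldehyde | O=C1CC[C@H](C)C[C@H](O[Si](C(C)C)(C(C)C)C(C)C)C2=C(C)[C@H]([C@@H](CC=O)[C@H]1COC(C)=O)C(C)=C(O[Si](C(C)C)(C(C)C)C(C)C)[C@@H]2OCc1ccc(OC)cc1
F8 | step 21 | primary alcohol | O=C1CC[C@H](C)C[C@H](O[Si](C(C)C)(C(C)C)C(C)C)C2=C(C)[C@H]([C@@H](CCO)[C@H]1COC(C)=O)C(C)=C(O[Si](C(C)C)(C(C)C)C(C)C)[C@@H]2OCc1ccc(OC)cc1
F9 | step 21 | primary iodide | O=C1CC[C@H](C)C[C@H](O[Si](C(C)C)(C(C)C)C(C)C)C2=C(C)[C@H]([C@@H](CCI)[C@H]1COC(C)=O)C(C)=C(O[Si](C(C)C)(C(C)C)C(C)C)[C@@H]2OCc1ccc(OC)cc1
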